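**Retrosynthetic overview**

1. The target is disconnected first at the 4‑O‑methyl group of ring A (the trimethoxyphenyl ring), giving the 4‑hydroxy (syringyl) oxolane, and then at O1–C2, giving an acyclic 2,3‑dibenzylbutane‑1,4‑diol.
2. Feature used (oxolane O1, C2, C3, C4, C5; C6 = CH2OH carbon on C3; C7 = benzylic CH2 on C4 leading to ring B): C2 carries ring A, is benzylic and stands para to the C4 oxygen of ring A. With that oxygen free as OH, C2 can become the exocyclic carbon of a para‑quinone methide, which the C5 hydroxyl captures as O1.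
3. The diol comes from LiAlH4 opening and debenzylation of a trans‑α,β‑dibenzyl‑γ‑butyrolactone, made by enolate alkylation (sets C3) of (S)‑β‑veratryl‑γ‑butyrolactone with O‑benzylsyringyl bromide (from syringaldehyde).
4. The lactone comes from the Stobbe half‑ester of veratraldehyde and dimethyl succinate by asymmetric hydrogenation (sets C4) and chemoselective ester reduction.
5. Ring order: the butyrolactone is only a stereocontrol scaffold and is opened again; the oxolane, the one ring of the target, is closed in the penultimate step, where C2 is also set.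

Key step: step 10

Assumption: the sense of induction in step 2 ((R,R)‑Et‑DuPHOS giving the (S)‑succinate) is assigned by analogy with itaconate‑type half‑esters and is to be confirmed at the β‑veratryl lactone stage by chiral HPLC and sign of rotation; the antipodal ligand is equally available.

**Route**

Step 1
Reactants: 1 3,4-dimethoxybenzaldehyde; 2 dimethyl succinate
Product: 4 (E)-4-(3,4-dimethoxyphenyl)-3-(methoxycarbonyl)but-3-enoic acid, via paraconic ester 3 (not isolated)
Conditions: NaOMe (2 equiv), MeOH, reflux; then aq HCl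
Reagents that add atoms: none
Why: Stobbe condensation, in which the succinate enolate adds to the aldehyde, the aldolate lactonises to paraconic ester 3 and base-induced E1cB opening of that lactone should give the (E)-alkylidene half-ester, its carboxylate preventing a second condensation.

Step 2
Reactants: 4 (E)-4-(3,4-dimethoxyphenyl)-3-(methoxycarbonyl)but-3-enoic acid
Product: 5 (3S)-4-(3,4-dimethoxyphenyl)-3-(methoxycarbonyl)butanoic acid
Conditions: H2 (5 bar), [Rh(cod)((R,R)-Et-DuPHOS)]BF4 (0.5 mol%), NaOMe (10 mol%), MeOH, rt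
Reagents that add atoms: none
Why: Rhodium-catalysed asymmetric hydrogenation of an itaconate-type half-ester, in which the alkene and the CH2CO2 carbonyl chelate the metal and the C2-symmetric bisphospholane should deliver hydrogen to one alkene face, setting the future C4 stereocentre as S.

Step 3
Reactants: 5 (3S)-4-(3,4-dimethoxyphenyl)-3-(methoxycarbonyl)butanoic acid
Product: 8 (4S)-4-(3,4-dimethoxybenzyl)oxolan-2-one, via potassium carboxylate 6 (not isolated), via hydroxy acid 7 (not isolated)
Conditions: KOH (1.0 equiv), EtOH, 0 °C; then CaCl2, NaBH4 (Ca(BH4)2 formed in situ), EtOH, −10 °C → rt; then 2 M HCl, rt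
Reagents that add atoms: none
Why: Chemoselective borohydride reduction followed by acid-catalysed lactonisation, the carboxylate salt being inert to Ca(BH4)2 while the methyl ester is reduced to the primary alcohol, with no bond to the stereocentre being touched.

Step 4
Reactants: 9 4-hydroxy-3,5-dimethoxybenzaldehyde (syringaldehyde)
Product: 10 4-(benzyloxy)-3,5-dimethoxybenzaldehyde
Conditions: BnBr, K2CO3, DMF, 60 °C
Reagents that add atoms: benzyl bromide, BrCc1ccccc1
Why: Williamson ether synthesis on the hindered but acidic syringyl phenol, which masks the phenol for the enolate and hydride steps that follow.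

Step 5
Reactants: 10 4-(benzyloxy)-3,5-dimethoxybenzaldehyde
Product: 11 [4-(benzyloxy)-3,5-dimethoxyphenyl]methanol
Conditions: NaBH4, MeOH, 0 °C → rt; aqueous work-up
Reagents that add atoms: none
Why: Borohydride reduction of an aryl aldehyde to the benzylic alcohol, to which the benzyl ether and methoxy groups are inert.

Step 6
Reactants: 11 [4-(benzyloxy)-3,5-dimethoxyphenyl]methanol
Product: 12 2-(benzyloxy)-5-(bromomethyl)-1,3-dimethoxybenzene
Conditions: PBr3 (0.4 equiv), CH2Cl2, 0 °C; used at once
Reagents that add atoms: phosphorus tribromide, BrP(Br)Br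
Why: Conversion of a benzylic alcohol to the bromide by PBr3 (bromide displacement of the intermediate phosphite ester), the short contact at 0 °C sparing the aryl benzyl ether.

Step 7
Reactants: 8 (4S)-4-(3,4-dimethoxybenzyl)oxolan-2-one; 12 2-(benzyloxy)-5-(bromomethyl)-1,3-dimethoxybenzene
Product: 14 (3S,4S)-3-[4-(benzyloxy)-3,5-dimethoxybenzyl]-4-(3,4-dimethoxybenzyl)oxolan-2-one, via lithium enolate 13 (not isolated)
Conditions: LiN(iPr)2 (LDA, 1.05 equiv), THF, −78 °C; then 12 (1.1 equiv), DMPU, −78 → −30 °C
Reagents that add atoms: none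
Why: Alkylation of a γ-butyrolactone lithium enolate, in which the benzylic bromide should approach the enolate face anti to the C4 benzyl group (1,2-induction), setting C3 trans to C4 (3S).

Step 8
Reactants: 14 (3S,4S)-3-[4-(benzyloxy)-3,5-dimethoxybenzyl]-4-(3,4-dimethoxybenzyl)oxolan-2-one
Product: 15 (2S,3S)-2-[4-(benzyloxy)-3,5-dimethoxybenzyl]-3-(3,4-dimethoxybenzyl)butane-1,4-diol
Conditions: LiAlH4, THF, 0 °C → rt; then H2O, aq NaOH
Reagents that add atoms: none
Why: LiAlH4 reduction of a lactone to the 1,4-diol, which leaves both stereocentres and the benzyl ether untouched.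

Step 9
Reactants: 15 (2S,3S)-2-[4-(benzyloxy)-3,5-dimethoxybenzyl]-3-(3,4-dimethoxybenzyl)butane-1,4-diol
Product: 16 (2S,3S)-2-(3,4-dimethoxybenzyl)-3-(4-hydroxy-3,5-dimethoxybenzyl)butane-1,4-diol
Conditions: H2 (1 atm), Pd/C (10% palladium on carbon), EtOAc/EtOH, rt
Reagents that add atoms: none
Why: Hydrogenolysis of an aryl benzyl ether over palladium, done before ring closure because at this stage the molecule holds no other benzylic C–O bond that could be cleaved.

Step 10
Reactants: 16 (2S,3S)-2-(3,4-dimethoxybenzyl)-3-(4-hydroxy-3,5-dimethoxybenzyl)butane-1,4-diol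
Product: 18 4-[(2R,3S,4S)-4-(3,4-dimethoxybenzyl)-3-(hydroxymethyl)oxolan-2-yl]-2,6-dimethoxyphenol, via para-quinone methide 17 (not isolated)
Conditions: DDQ (1.0 equiv, added slowly as a solution in 1,4-dioxane), CH2Cl2 (about 0.01 M), 0 °C; then filtration and aq NaHCO3 wash
Reagents that add atoms: none
Why: DDQ should remove a hydride (through a charge-transfer complex) from the benzylic CH2 para to the only free phenol, giving para-quinone methide 17, and the C5 hydroxyl then adds in an oxa-1,6-conjugate fashion to the exocyclic carbon, rearomatising ring A and forming the O1–C2 bond. The closest known reaction type is the oxidation of 4-alkyl-2,6-dimethoxyphenols to para-quinone methides by DDQ or Ag2O with intramolecular capture by a hydroxyl group, the laboratory counterpart of furanoid lignan biosynthesis. The oxolane closes in a 5-exo-trig mode, whereas the C6 hydroxyl could only close a strained oxetane and should therefore stay free. The new C2 stereocentre is under substrate control: the C3 hydroxymethyl and C4 benzyl groups lie cis on one face of the developing ring, so the aryl group should end on the opposite face (2R, 2,3-trans), which is also the more stable isomer should the addition be reversible. The step needs chemoselectivity for ring A, secured by ring B having no free hydroxyl and by one equivalent of oxidant at 0 °C, and it needs O- over C-capture, secured by the absence of strong acid (the spent hydroquinone precipitates from CH2Cl2), since Friedel–Crafts closure of ring B onto C2 to an aryltetralin is expected only under acidic equilibration. Slow addition of exactly one equivalent of DDQ at high dilution is meant to keep the product phenol from a second oxidation at its new benzylic ether carbon and to suppress intermolecular capture.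

Step 11
Reactants: 18 4-[(2R,3S,4S)-4-(3,4-dimethoxybenzyl)-3-(hydroxymethyl)oxolan-2-yl]-2,6-dimethoxyphenol
Product: 19 [(2R,3S,4S)-4-(3,4-dimethoxybenzyl)-2-(3,4,5-trimethoxyphenyl)oxolan-3-yl]methanol
Conditions: MeI, K2CO3, DMF, rt
Reagents that add atoms: iodomethane, CI
Why: Williamson O-methylation, in which K2CO3 deprotonates only the phenol and not the primary alcohol, so that the phenoxide alone is methylated and no stereocentre is affected.

**Compound list**

1 | 3,4-dimethoxybenzaldehyde | COc1ccc(C=O)cc1OC | starting material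
2 | dimethyl succinate | COC(=O)CCC(=O)OC | starting material
3 | methyl 2-(3,4-dimethoxyphenyl)-5-oxooxolane-3-carboxylate (paraconic ester, racemic diastereomer mixture, not isolated) | COC(=O)C1CC(=O)OC1c1ccc(OC)c(OC)c1 | intermediate
4 | (E)-4-(3,4-dimethoxyphenyl)-3-(methoxycarbonyl)but-3-enoic acid | COC(=O)/C(CC(=O)O)=C/c1ccc(OC)c(OC)c1 | intermediate
5 | (3S)-4-(3,4-dimethoxyphenyl)-3-(methoxycarbonyl)butanoic acid | COC(=O)[C@@H](Cc1ccc(OC)c(OC)c1)CC(=O)O | intermediate
6 | potassium (3S)-4-(3,4-dimethoxyphenyl)-3-(methoxycarbonyl)butanoate (not isolated) | [K+].COC(=O)[C@@H](Cc1ccc(OC)c(OC)c1)CC(=O)[O-] | intermediate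
7 | (3S)-4-(3,4-dimethoxyphenyl)-3-(hydroxymethyl)butanoic acid (not isolated) | OC[C@@H](Cc1ccc(OC)c(OC)c1)CC(=O)O | intermediate
8 | (4S)-4-(3,4-dimethoxybenzyl)oxolan-2-one | O=C1C[C@H](Cc2ccc(OC)c(OC)c2)CO1 | intermediate
9 | 4-hydroxy-3,5-dimethoxybenzaldehyde (syringaldehyde) | COc1cc(C=O)cc(OC)c1O | starting material
10 | 4-(benzyloxy)-3,5-dimethoxybenzaldehyde | COc1cc(C=O)cc(OC)c1OCc1ccccc1 | intermediate
11 | [4-(benzyloxy)-3,5-dimethoxyphenyl]methanol | COc1cc(CO)cc(OC)c1OCc1ccccc1 | intermediate
12 | 2-(benzyloxy)-5-(bromomethyl)-1,3-dimethoxybenzene | COc1cc(CBr)cc(OC)c1OCc1ccccc1 | intermediate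
13 | lithium (4S)-4-(3,4-dimethoxybenzyl)-4,5-dihydrofuran-2-olate (not isolated) | [Li+].[O-]C1=C[C@H](Cc2ccc(OC)c(OC)c2)CO1 | intermediate
14 | (3S,4S)-3-[4-(benzyloxy)-3,5-dimethoxybenzyl]-4-(3,4-dimethoxybenzyl)oxolan-2-one | COc1ccc(C[C@@H]2COC(=O)[C@H]2Cc3cc(OC)c(OCc4ccccc4)c(OC)c3)cc1OC | intermediate
15 | (2S,3S)-2-[4-(benzyloxy)-3,5-dimethoxybenzyl]-3-(3,4-dimethoxybenzyl)butane-1,4-diol | COc1ccc(C[C@H](CO)[C@H](Cc2cc(OC)c(OCc3ccccc3)c(OC)c2)CO)cc1OC | intermediate
16 | (2S,3S)-2-(3,4-dimethoxybenzyl)-3-(4-hydroxy-3,5-dimethoxybenzyl)butane-1,4-diol | COc1ccc(C[C@H](CO)[C@H](Cc2cc(OC)c(O)c(OC)c2)CO)cc1OC | intermediate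
17 | 4-[(2S,3S)-3-(3,4-dimethoxybenzyl)-4-hydroxy-2-(hydroxymethyl)butylidene]-2,6-dimethoxycyclohexa-2,5-dien-1-one (not isolated) | COC1=CC(=C[C@H](CO)[C@@H](CO)Cc2ccc(OC)c(OC)c2)C=C(OC)C1=O | intermediate
18 | 4-[(2R,3S,4S)-4-(3,4-dimethoxybenzyl)-3-(hydroxymethyl)oxolan-2-yl]-2,6-dimethoxyphenol | COc1ccc(C[C@@H]2CO[C@@H](c3cc(OC)c(O)c(OC)c3)[C@@H]2CO)cc1OC | intermediate
19 | [(2R,3S,4S)-4-(3,4-dimethoxybenzyl)-2-(3,4,5-trimethoxyphenyl)oxolan-3-yl]methanol | COc1ccc(C[C@@H]2CO[C@@H](c3cc(OC)c(OC)c(OC)c3)[C@@H]2CO)cc1OC | target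

**Step count**

Total: 11 steps. Longest linear sequence: 8 steps (1, 2, 3, 7, 8, 9, 10, 11 from 3,4-dimethoxybenzaldehyde; the branch 4, 5, 6 from syringaldehyde joins at step 7 and is equally long).

**Steps most likely to fail**

Step 10. The product phenol may be oxidised a second time at the C2–H of its new benzylic ether, the quinone methide may be captured by ring B in a Friedel–Crafts closure, or facial control at C2 may be weak. The fallback replaces phenol oxidation by redox-neutral benzylic ionisation; it sets out from 8 and comes back at 19. Enolate 13 of lactone 8 (LiN(iPr)2, THF, −78 °C) is added to commercial 3,4,5-trimethoxybenzaldehyde (COc1cc(C=O)cc(OC)c1OC), the aldehyde approaching anti to the C4 benzyl group, to give (3R,4S)-4-(3,4-dimethoxybenzyl)-3-[hydroxy(3,4,5-trimethoxyphenyl)methyl]oxolan-2-one F1 as a mixture of carbinol epimers. LiAlH4 in THF opens it to the triol (2S,3S)-2-(3,4-dimethoxybenzyl)-3-[hydroxy(3,4,5-trimethoxyphenyl)methyl]butane-1,4-diol F2. Catalytic 10-camphorsulfonic acid in CH2Cl2 at 0 °C ionises the benzylic alcohol, both epimers converging on one cation, and the C5 hydroxyl closes the oxolane with the aryl group trans to the C3 substituent, which should give 19 directly without steps 4–6 and 9–11.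

Step 7. The electron-rich benzylic bromide 12 may decompose before it is captured, proton exchange between product and enolate may lead to double alkylation, or trans selectivity may be incomplete. The fallback replaces alkylation by aldol addition and hydrogenolytic deoxygenation; it sets out from 8 (with aldehyde 10) and comes back at 16. Enolate 13 is added to aldehyde 10 at −78 °C to give (3R,4S)-3-{[4-(benzyloxy)-3,5-dimethoxyphenyl](hydroxy)methyl}-4-(3,4-dimethoxybenzyl)oxolan-2-one F3. Hydrogenation over Pd/C in EtOAc/AcOH removes the benzylic hydroxyl and the O-benzyl group in one operation to give (3S,4S)-4-(3,4-dimethoxybenzyl)-3-(4-hydroxy-3,5-dimethoxybenzyl)oxolan-2-one F4. Excess LiAlH4 in THF then reduces this lactone to diol 16.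

Step 2. Enantiofacial discrimination may be insufficient, or hydrogen may be delivered in the opposite sense. The fallback replaces asymmetric catalysis by classical resolution; it sets out from 4 and comes back at 5. Hydrogenation of 4 over Pd/C in MeOH gives racemic 4-(3,4-dimethoxyphenyl)-3-(methoxycarbonyl)butanoic acid F5. Its salt with 1-phenylethylamine, as the single enantiomer that makes the salt of the (S)-acid the less soluble one, is recrystallised from isopropanol to constant rotation to give 1-phenylethylammonium (3S)-4-(3,4-dimethoxyphenyl)-3-(methoxycarbonyl)butanoate F6. Dilute HCl then releases 5, and the same crystallisation can upgrade partially enriched 5.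

**Further compounds**

F1 | step 10 | (3R,4S)-4-(3,4-dimethoxybenzyl)-3-[hydroxy(3,4,5-trimethoxyphenyl)methyl]oxolan-2-one (carbinol epimers) | COc1ccc(C[C@@H]2COC(=O)[C@H]2C(O)c3cc(OC)c(OC)c(OC)c3)cc1OC
F2 | step 10 | (2S,3S)-2-(3,4-dimethoxybenzyl)-3-[hydroxy(3,4,5-trimethoxyphenyl)methyl]butane-1,4-diol (carbinol epimers) | COc1ccc(C[C@H](CO)[C@H](C(O)c2cc(OC)c(OC)c(OC)c2)CO)cc1OC
F3 | step 7 | (3R,4S)-3-{[4-(benzyloxy)-3,5-dimethoxyphenyl](hydroxy)methyl}-4-(3,4-dimethoxybenzyl)oxolan-2-one (carbinol epimers) | COc1ccc(C[C@@H]2COC(=O)[C@H]2C(O)c3cc(OC)c(OCc4ccccc4)c(OC)c3)cc1OC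
F4 | step 7 | (3S,4S)-4-(3,4-dimethoxybenzyl)-3-(4-hydroxy-3,5-dimethoxybenzyl)oxolan-2-one | COc1ccc(C[C@@H]2COC(=O)[C@H]2Cc3cc(OC)c(O)c(OC)c3)cc1OC
F5 | step 2 | racemic 4-(3,4-dimethoxyphenyl)-3-(methoxycarbonyl)butanoic acid | COC(=O)C(Cc1ccc(OC)c(OC)c1)CC(=O)O
F6 | step 2 | 1-phenylethylammonium (3S)-4-(3,4-dimethoxyphenyl)-3-(methoxycarbonyl)butanoate (one enantiomer of the amine, drawn without its configuration) | COC(=O)[C@@H](Cc1ccc(OC)c(OC)c1)CC(=O)[O-].CC([NH3+])c1ccccc1
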